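Per hour was the unit I chose: one constant in reciprocal hours, read from the fall of the unreacted substrate, to tell me what the flask would keep at the end.

| setting | midnight | noon | winter | flask |
|---|---|---|---|---|
| left-handed substrate | 0.70 M | 1.1 M | 0.50 M | 0.50 M |
| right-handed substrate | 0.70 M | 1.1 M | 0.50 M | 0.50 M |
| gas | 23 mM (held) | 23 mM (held) | 23 mM (held) | 23 mM (held) |
| free catalyst | 25 mM | 25 mM | 50 mM | 25 mM |
| racemization catalyst | 0.50 mM | 0.50 mM | 0.50 mM | 0.50 mM |
| remark | run made earlier | run made earlier | run made earlier |  |
| time |  |  |  | 8.0 h |

| run | time / h | left-handed product / % | right-handed product / % | left-handed substrate / % |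
|---|---|---|---|---|
| midnight | 0.667 | 16.1 | 4.2 | 38.1 |
| midnight | 2.00 | 42.4 | 8.3 | 23.9 |
| midnight | 3.00 | 53.9 | 13.9 | 13.6 |
| midnight | 5.00 | 63.0 | 24.6 | 5.0 |
| midnight | 8.00 | 61.1 | 35.8 | 0.4 |
| midnight | 10.0 | 58.6 | 42.8 | 0 |
| noon | 0.667 | 13.0 | 1.6 | 41.2 |
| noon | 2.00 | 35.1 | 9.5 | 27.0 |
| noon | 3.00 | 49.7 | 12.5 | 18.1 |
| noon | 5.00 | 61.2 | 21.6 | 5.3 |
| noon | 8.00 | 62.4 | 35.2 | 1.5 |
| noon | 10.0 | 60.2 | 41.2 | 1.2 |
| winter | 0.833 | 32.7 | 5.7 | 28.2 |
| winter | 1.33 | 45.6 | 8.6 | 19.8 |
| winter | 2.50 | 65.8 | 16.8 | 7.3 |
| winter | 5.00 | 68.1 | 29.3 | 0 |
| winter | 10.0 | 56.3 | 41.5 | 1.6 |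

(standard deviation of a reading: 1 percentage point)

- left-handed product and right-handed product together, in percent of the left-handed substrate and right-handed substrate charged together, at 8.0 h
- excess of left-handed product over right-handed product in the product at 8.0 h
- whether the exchange between left-handed substrate and right-handed substrate keeps pace with the reaction: how far the product's excess at 8.0 h gets from its value without exchange to its value with instant exchange (above 80% keeps pace, below 20% hardly takes part, else lags behind)

- free catalyst is single-handed; left-handed substrate and right-handed substrate are mirror images of each other, charged as a racemate, each of them at the stated concentration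
- the numbers in the tables scatter by 1 percentage point (one standard deviation)
- at the start none of the gas is in solution
- an excess is the difference of the two amounts in percent of their sum
- an excess is below zero if the other one leads

1. I took the percent of both substrates unreacted, which is what the two products leave over, and defined the pseudo-first-order constant as the logarithm of its fall divided by the hours between. In the midnight run, from 2.00 h to 5.00 h, this gave 0.460 h⁻¹.

2. The noon run, over the same hours and with more substrate than the midnight run, gave 0.390 h⁻¹, so I took the order in substrate as about one.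

3. The winter run, read from 1.33 h to 2.50 h, gave 0.827 h⁻¹, twice the midnight value on twice the free catalyst but also on less substrate and over other hours; since step 2 had shown the constant little moved by substrate, I scaled it with free catalyst.

4. The weak link was the opening. The midnight run's first 2.00 h gave 0.354 h⁻¹, less than the later constant, and I read this as the gas still dissolving. A single opening constant would put the flask at 94.1%, so I kept the midnight opening and ran the later constant from there, which gave 96.9%.

5. The forecast, higher than my figure, said 98%, excess 25%, keeps pace: “so the flask should reach about 97–98% by 8 h”.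

The flask gave 98.6%, excess 24.9%, and keeps pace, at 98% of the way. The reagent in this flask stood at 0.0119 M after 0.800 h and 0.0212 M after 8.00 h. Read back, the flask's yield means a constant of 0.530 h⁻¹ on average over the whole run, more than the 0.460 h⁻¹ I had read in the midnight run.

    left-handed product ⇌ right-handed product (k = 2.94 × 10⁻⁵ s⁻¹)
    reagent + free catalyst + left-handed substrate → free catalyst + left-handed product (k = 0.696 M⁻² s⁻¹)
    reagent ⇌ dormant form (K = 60.0, k = 0.00547 s⁻¹)
    left-handed substrate + racemization catalyst ⇌ right-handed substrate + racemization catalyst, rate k4*[racemization catalyst]*[left-handed substrate] forward; the back reaction follows from the equilibrium constant (k = 1.25 M⁻¹ s⁻¹)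
    reagent + free catalyst + right-handed substrate → free catalyst + right-handed product (k = 0.0651 M⁻² s⁻¹)
    gas ⇌ reagent, rate k6*(csat - [reagent]) (kL = 0.0119 s⁻¹)

Scaled to the neighbour flask with 0.015 M free catalyst, that constant gives 92.1%. The neighbour flask gave 93.1%.

The data were computed with constants of no real substance; scatter was added.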